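**Overview**

Target: the C7–C5' linked dimer of (1S,4R)-8-hydroxycalamenene (calamenene numbering: C1 methyl, C4 isopropyl, C6 methyl, C8 oxygen; primes for the unit joined through C5').
Cuts: arene B at C7'–C8' and C8'–C8a' (C8' goes back to carbon monoxide), then C7–C5' (aryl-metal addition to a dienone) and C5'–C4a' (alkenyl triflate plus methacrolein); arene A is taken apart the same way at C7–C8, C8–C8a and C5–C4a.
Forward: both saturated rings are the intact ring of (+)-menthone; arene A is annulated first by a carbonylative [5+1] closure, its C7 is then bonded to the carbon that becomes C5', and arene B is annulated last around that carbon.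
Stereochemistry: C1/C1' (S) and C4/C4' (R) are C5 and C2 of (+)-menthol and never become sp2; every other centre made on the way ends as an arene carbon.
Enabling feature: arene B is the chain C8a'=C4a'–C5'–C6'(CH3)=C7' plus the oxygen-bearing C8' between its two ends, and on arene A both neighbours of C7 are filled (C6–CH3, C8–O), so a dienylketene on this chain can only close C8'–C8a'.

Key step: step 11

Assumption: the target string gives no descriptor for the C7–C5' axis, so the axis is treated as unassigned; the atropisomer or atropisomers formed in step 11 are carried on and separated at compound 24 if two persist.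

**Route**

Step 1
Reactants: 1 (+)-menthol, (1S,2R,5S)-2-isopropyl-5-methylcyclohexan-1-ol
Product: 2 (+)-menthone, (2R,5S)-2-isopropyl-5-methylcyclohexan-1-one
Conditions: Dess–Martin periodinane, CH2Cl2, 0 → 23 °C
Reagents that add atoms: none
Why: Dess–Martin oxidation of a secondary alcohol under near-neutral, non-enolising conditions, so the isopropyl-bearing α-carbon should not epimerise to isomenthone (the hindered carbinol is the reason a nitroxyl/bleach oxidation is not chosen).

Step 2
Reactants: 2 (+)-menthone
Product: 4 (3S,6R)-6-isopropyl-3-methylcyclohex-1-en-1-yl trifluoromethanesulfonate, via kinetic lithium enolate 3 (not isolated)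
Conditions: LiN(iPr)2, THF, −78 °C; PhNTf2, −78 → 0 °C; aq. NH4Cl
Reagents that add atoms: N-phenylbis(trifluoromethanesulfonimide), O=S(=O)(N(c1ccccc1)S(=O)(=O)C(F)(F)F)C(F)(F)F
Why: Enol triflate synthesis by irreversible kinetic deprotonation at the α-CH2 (the less hindered side) and O-sulfonylation, which places the double bond at the future C4a=C8a and leaves the isopropyl-bearing centre untouched.

Step 3
Reactants: 4 (3S,6R)-6-isopropyl-3-methylcyclohex-1-en-1-yl trifluoromethanesulfonate; 5 methacrolein (2-methylprop-2-enal)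
Product: 6 dienol, 1-[(3S,6R)-6-isopropyl-3-methylcyclohex-1-en-1-yl]-2-methylprop-2-en-1-ol, both carbinol epimers
Conditions: CrCl2 (4 equiv), NiCl2 (2 mol %), DMF, 23 °C; aq. work-up
Reagents that add atoms: none
Why: Nozaki–Hiyama–Kishi coupling, in which zerovalent nickel activates the alkenyl triflate and the resulting alkenyl(trivalent chromium) species adds 1,2 to the enal under non-basic conditions to form C4a–C5; the carbinol centre is uncontrolled and is erased in step 5 or step 8.

Step 4
Reactants: 6 dienol (about half of the material; the rest goes to step 8)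
Product: 7 dienyl acetate, 1-[(3S,6R)-6-isopropyl-3-methylcyclohex-1-en-1-yl]-2-methylprop-2-en-1-yl acetate, both epimers
Conditions: Ac2O, NEt3, DMAP (cat.), CH2Cl2, 0 °C
Reagents that add atoms: acetic anhydride, CC(=O)OC(C)=O
Why: DMAP-catalysed O-acetylation of a secondary alcohol under basic conditions, which avoids ionising the doubly allylic carbinol.

Step 5
Reactants: 7 dienyl acetate; 8 carbon monoxide
Product: 12 (1S,4R)-8-acetoxycalamenene, via dienylketene 9 (not isolated), via cyclohexadienone 10 (not isolated), via 8-hydroxycalamenene 11 (not isolated)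
Conditions: PdCl2(PPh3)2 (5 mol %), CO (60 atm), Ac2O (2 equiv), NEt3 (2 equiv), toluene, 150 °C
Reagents that add atoms: acetic anhydride, CC(=O)OC(C)=O
Why: Palladium-catalysed cyclocarbonylation of a pentadienyl acetate (the doubly allylic acetate gives the same η3-pentadienylpalladium complex as a 2,4-pentadienyl acetate): CO inserts at the CH2 terminus C7, base gives ketene 9, a 6π electrocyclisation closes C8–C8a of arene A, and tautomerisation to 11 and O-acetylation follow, with no new stereocentre and C1/C4 as spectators.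

Step 6
Reactants: 12 (1S,4R)-8-acetoxycalamenene
Product: 11 (1S,4R)-8-hydroxycalamenene, (5R,8S)-5-isopropyl-3,8-dimethyl-5,6,7,8-tetrahydronaphthalen-1-ol, here isolated
Conditions: K2CO3 (0.2 equiv), MeOH, 23 °C
Reagents that add atoms: none
Why: Base-catalysed transesterification (methanolysis) of an aryl acetate, which is fast because phenoxide is a good leaving group and nothing else in the molecule is base-sensitive.

Step 7
Reactants: 11 (1S,4R)-8-hydroxycalamenene
Product: 14 (1S,4R)-8-(methoxymethoxy)calamenene, via sodium phenoxide 13 (not isolated)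
Conditions: NaH, DMF, 0 °C; MOMCl, 0 → 23 °C
Reagents that add atoms: chloromethyl methyl ether, COCCl
Why: Williamson-type O-alkylation of the peri-hindered phenoxide with a reactive α-chloro ether; the MOM ether protects the phenol and directs the lithiation of step 9.

Step 8
Reactants: 6 dienol (second portion)
Product: 15 dienone, 1-[(3S,6R)-6-isopropyl-3-methylcyclohex-1-en-1-yl]-2-methylprop-2-en-1-one
Conditions: MnO2 (activated, excess), CH2Cl2, 23 °C; filtered and used at once
Reagents that add atoms: none
Why: Allylic alcohol oxidation with MnO2 under neutral heterogeneous conditions, which avoids acid-induced Nazarov closure and base-induced vinylogous enolisation at the methyl-bearing γ-centre of the cross-conjugated dienone.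

Step 9
Reactants: 14 (1S,4R)-8-(methoxymethoxy)calamenene; 15 dienone
Product: 18 aryl divinyl carbinol, [(1S,4R)-8-(methoxymethoxy)calamenen-7-yl][(3S,6R)-6-isopropyl-3-methylcyclohex-1-en-1-yl](prop-1-en-2-yl)methanol (both carbinol epimers), via aryllithium 16 (not isolated), via arylcerium dichloride 17 (not isolated)
Conditions: 14: n-BuLi, TMEDA, Et2O, 0 → 23 °C; CeCl3 (anhydrous), THF, −78 °C; then 15, −78 → −40 °C; aq. NH4Cl
Reagents that add atoms: none
Why: Directed ortho-metalation at C7 (the only ring position ortho to the OMOM group, the situation of a thymol ether) followed by organocerium 1,2-addition, the oxophilic and weakly basic cerium reagent favouring attack at the carbonyl over conjugate addition to the isopropenyl terminus and over γ-deprotonation; this forms C7–C5', and the uncontrolled carbinol centre is erased in step 11.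

Step 10
Reactants: 18 aryl divinyl carbinol
Product: 20 tertiary dienyl acetate (acetate of 18), via potassium alkoxide 19 (not isolated)
Conditions: KN(SiMe3)2, THF, −78 °C; AcCl, −78 → 0 °C; aq. NaHCO3; NEt3-deactivated silica
Reagents that add atoms: acetyl chloride, CC(=O)Cl
Why: O-acylation of a preformed hindered tertiary alkoxide under base-only conditions, which should avoid ionising the benzylic, doubly allylic C5'–O bond; any allylic shift to the primary acetate would be harmless because both isomers give the same η3 complex in step 11.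

Step 11
Reactants: 20 tertiary dienyl acetate; 8 carbon monoxide
Product: 24 (1S,4R,1'S,4'R)-8'-acetoxy-8-(methoxymethoxy)-7,5'-bicalamenene, via dienylketene 21 (not isolated), via cyclohexadienone 22 (not isolated), via mono-MOM phenol 23 (not isolated)
Conditions: PdCl2(PPh3)2 (10 mol %), CO (70 atm), Ac2O (3 equiv), NEt3 (3 equiv), toluene, 160 °C
Reagents that add atoms: acetic anhydride, CC(=O)OC(C)=O
Why: Zerovalent palladium, formed from the divalent precatalyst under CO and NEt3, ionises the tertiary acetate to an η3-pentadienylpalladium acetate, CO inserts at the unhindered CH2 terminus C7' to give a 3,5-dienoyl palladium species, and NEt3/Ac2O turn it into dienylketene 21, whose ketene carbon is C8'. The closest known reaction type is the palladium-catalysed cyclocarbonylation of 2,4-pentadienyl acetates to aryl acetates (and of cinnamyl acetates to 1-naphthyl acetates), of which this is a more crowded case with the same mechanism. Arene B (C4a', C5', C6', C7', C8', C8a') closes by thermal disrotatory 6π electrocyclisation of 21, which forms C8'–C8a' after CO insertion has formed C7'–C8'; dienone 22 tautomerises to phenol 23, Ac2O traps it as 24, and the sp3 C7–C5' bond thereby becomes the biaryl bond. No stereocentre is created: the C8a' centre of 22 is lost on aromatisation, C1' and C4' are not involved, and the axis forms as the hot reaction dictates. The step needs CO insertion to outrun β-hydride loss from the η1 isomer at C8a' (C1'–H) and acid-induced 4π Nazarov-type closure of the pentadienyl cation, which high CO pressure and the amine-buffered medium should secure, and it needs C7' and C4a' cis about C5'=C6', which η3–η1 interconversion supplies with aromatisation as the irreversible exit. Closure onto arene A to a naphthol is excluded because both positions ortho to C7 are substituted (C6–CH3, C8–OMOM), and CO insertion at the other terminus C8a' would lead to the same six-membered ring.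

Step 12
Reactants: 24 8'-acetoxy-8-(methoxymethoxy)-7,5'-bicalamenene
Product: 23 (1S,4R,1'S,4'R)-8'-hydroxy-8-(methoxymethoxy)-7,5'-bicalamenene, here isolated
Conditions: K2CO3 (0.2 equiv), MeOH/THF (degassed), 23 °C
Reagents that add atoms: none
Why: Base-catalysed methanolysis of the aryl acetate as in step 6; the MOM ether is stable to base and exclusion of air protects the electron-rich phenoxide.

Step 13
Reactants: 23 8'-hydroxy-8-(methoxymethoxy)-7,5'-bicalamenene
Product: 25 target, (1S,4R,1'S,4'R)-7,5'-bicalamenene-8,8'-diol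
Conditions: HCl (cat., methanolic), MeOH, 40 °C
Reagents that add atoms: none
Why: Acid-catalysed acetal exchange of the MOM ether with methanol frees the second phenol; the biaryl bond and the benzylic centres C1/C1' and C4/C4' are inert to dilute acid.

**Compound list**

1 | (+)-menthol, (1S,2R,5S)-2-isopropyl-5-methylcyclohexan-1-ol | C[C@H]1CC[C@@H]([C@H](C1)O)C(C)C | starting material
2 | (+)-menthone, (2R,5S)-2-isopropyl-5-methylcyclohexan-1-one | O=C1C[C@@H](C)CC[C@@H]1C(C)C | intermediate
3 | kinetic lithium enolate of 2, lithium (3S,6R)-6-isopropyl-3-methylcyclohex-1-en-1-olate | [Li]OC1=C[C@@H](C)CC[C@@H]1C(C)C | intermediate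
4 | (3S,6R)-6-isopropyl-3-methylcyclohex-1-en-1-yl trifluoromethanesulfonate | FC(F)(F)S(=O)(=O)OC1=C[C@@H](C)CC[C@@H]1C(C)C | intermediate
5 | methacrolein | CC(=C)C=O | starting material
6 | dienol, 1-[(3S,6R)-6-isopropyl-3-methylcyclohex-1-en-1-yl]-2-methylprop-2-en-1-ol (carbinol epimers) | OC(C(C)=C)C1=C[C@@H](C)CC[C@@H]1C(C)C | intermediate
7 | dienyl acetate, acetate of 6 (epimers) | CC(=O)OC(C(C)=C)C1=C[C@@H](C)CC[C@@H]1C(C)C | intermediate
8 | carbon monoxide | [C-]#[O+] | starting material
9 | dienylketene, 4-[(3S,6R)-6-isopropyl-3-methylcyclohex-1-en-1-yl]-3-methylbuta-1,3-dien-1-one (C=C geometry not fixed) | O=C=CC(C)=CC1=C[C@@H](C)CC[C@@H]1C(C)C | intermediate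
10 | cyclohexadienone, 8a-H keto tautomer of 11, (5R,8S)-5-isopropyl-3,8-dimethyl-6,7,8,8a-tetrahydronaphthalen-1(5H)-one (8a epimers) | O=C1C=C(C)C=C2C1[C@@H](C)CC[C@@H]2C(C)C | intermediate
11 | (1S,4R)-8-hydroxycalamenene, (5R,8S)-5-isopropyl-3,8-dimethyl-5,6,7,8-tetrahydronaphthalen-1-ol | Oc1cc(C)cc2c1[C@@H](C)CC[C@@H]2C(C)C | intermediate
12 | (1S,4R)-8-acetoxycalamenene | CC(=O)Oc1cc(C)cc2c1[C@@H](C)CC[C@@H]2C(C)C | intermediate
13 | sodium phenoxide of 11 | [Na+].[O-]c1cc(C)cc2c1[C@@H](C)CC[C@@H]2C(C)C | intermediate
14 | (1S,4R)-8-(methoxymethoxy)calamenene | COCOc1cc(C)cc2c1[C@@H](C)CC[C@@H]2C(C)C | intermediate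
15 | dienone, 1-[(3S,6R)-6-isopropyl-3-methylcyclohex-1-en-1-yl]-2-methylprop-2-en-1-one | O=C(C(C)=C)C1=C[C@@H](C)CC[C@@H]1C(C)C | intermediate
16 | aryllithium, (1S,4R)-7-lithio-8-(methoxymethoxy)calamenene | [Li]c1c(C)cc2c(c1OCOC)[C@@H](C)CC[C@@H]2C(C)C | intermediate
17 | arylcerium dichloride, [(1S,4R)-8-(methoxymethoxy)calamenen-7-yl]cerium dichloride | Cl[Ce](Cl)c1c(C)cc2c(c1OCOC)[C@@H](C)CC[C@@H]2C(C)C | intermediate
18 | aryl divinyl carbinol, [(1S,4R)-8-(methoxymethoxy)calamenen-7-yl][(3S,6R)-6-isopropyl-3-methylcyclohex-1-en-1-yl](prop-1-en-2-yl)methanol (carbinol epimers) | COCOc1c(C(O)(C(C)=C)C3=C[C@@H](C)CC[C@@H]3C(C)C)c(C)cc2c1[C@@H](C)CC[C@@H]2C(C)C | intermediate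
19 | potassium alkoxide of 18 | [K+].[O-]C(C(C)=C)(C1=C[C@@H](C)CC[C@@H]1C(C)C)c1c(C)cc2c(c1OCOC)[C@@H](C)CC[C@@H]2C(C)C | intermediate
20 | tertiary dienyl acetate, acetate of 18 (epimers) | COCOc1c(C(OC(C)=O)(C(C)=C)C3=C[C@@H](C)CC[C@@H]3C(C)C)c(C)cc2c1[C@@H](C)CC[C@@H]2C(C)C | intermediate
21 | dienylketene, 4-aryl-4-[(3S,6R)-6-isopropyl-3-methylcyclohex-1-en-1-yl]-3-methylbuta-1,3-dien-1-one, aryl = (1S,4R)-8-(methoxymethoxy)calamenen-7-yl (C=C geometry not fixed) | O=C=CC(C)=C(C1=C[C@@H](C)CC[C@@H]1C(C)C)c1c(C)cc2c(c1OCOC)[C@@H](C)CC[C@@H]2C(C)C | intermediate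
22 | cyclohexadienone, 8a'-H keto tautomer of 23 (8a' epimers) | O=C1C=C(C)C(=C2C1[C@@H](C)CC[C@@H]2C(C)C)c3c(C)cc4c(c3OCOC)[C@@H](C)CC[C@@H]4C(C)C | intermediate
23 | (1S,4R,1'S,4'R)-8'-hydroxy-8-(methoxymethoxy)-7,5'-bicalamenene | Cc1cc2c(c(OCOC)c1-c1c(C)cc(O)c3c1[C@@H](C(C)C)CC[C@@H]3C)[C@@H](C)CC[C@@H]2C(C)C | intermediate
24 | (1S,4R,1'S,4'R)-8'-acetoxy-8-(methoxymethoxy)-7,5'-bicalamenene | Cc1cc2c(c(OCOC)c1-c1c(C)cc(OC(C)=O)c3c1[C@@H](C(C)C)CC[C@@H]3C)[C@@H](C)CC[C@@H]2C(C)C | intermediate
25 | (1S,4R,1'S,4'R)-7,5'-bicalamenene-8,8'-diol, CNP0145304.1 | Cc1cc2c(c(O)c1-c1c(C)cc(O)c3c1[C@@H](C(C)C)CC[C@@H]3C)[C@@H](C)CC[C@@H]2C(C)C | target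

**Totals**

Total step count: 13.
Longest linear sequence: 12 steps (1 → 2 → 4 → 6 → 7 → 12 → 11 → 14 → 18 → 20 → 24 → 23 → 25; step 8 is the side branch from 6).

**Steps most likely to fail**

Step 11. After ionisation of the crowded tertiary acetate, β-hydride loss or 4π closure of the pentadienyl system may be faster than CO insertion. The aryl group on C5' may also disfavour the ketene geometry needed for 6π closure, so arene B would not form cleanly. The fallback makes the C7–C5' bond by cross-coupling two finished arenes. It sets out from 11 and from 14 (through 16) and returns at 24. Phenol 11 is brominated para to the hydroxyl (Bu4NBr3, CH2Cl2/MeOH, 23 °C) to (1S,4R)-5-bromo-8-hydroxycalamenene F1. F1 is acetylated (Ac2O, pyridine) to (1S,4R)-5-bromo-8-acetoxycalamenene F2. Aryllithium 16, made from 14 as in step 9, is treated with ZnCl2 in THF to give arylzinc chloride F3. Negishi coupling of F3 with F2 (Pd2(dba)3, SPhos, THF/NMP, 70 °C), a known way to tetra-ortho-substituted biaryls that tolerates the aryl acetate, should give 24.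

Step 9. The hindered aryl metal may add to the exposed CH2 terminus of the isopropenyl ketone in conjugate fashion or remove the γ-proton of the dienone instead of attacking the carbonyl. The fallback brings in the small isopropenyl group last. It sets out from 4 (with 16 from 14) and returns at 18. Triflate 4 is formylated with palladium catalysis (Pd(PPh3)4, CO 3 atm, Bu3SnH, THF, 50 °C) to (3S,6R)-6-isopropyl-3-methylcyclohex-1-ene-1-carbaldehyde F4. Aryllithium 16 adds to this unhindered aldehyde at −78 °C to give the secondary aryl alkenyl carbinol F5. MnO2 in CH2Cl2 oxidises F5 to the aryl alkenyl ketone F6. Isopropenylmagnesium bromide with CeCl3 (THF, −78 °C) should then add 1,2 to F6 and give 18.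

Step 10. The tertiary, benzylic, doubly allylic acetate may ionise while it forms or is isolated (allylic shift, elimination or 4π closure), or O-acylation may fail for steric reasons. The fallback replaces it by its primary allylic isomer, which belongs to the substrate class of the known cyclocarbonylation. It sets out from 18 and returns at 24. Catalytic O3ReOSiPh3 (Et2O, −40 °C) should transpose the tertiary alcohol 1,3 to the conjugated primary dienol F7. Acetylation (Ac2O, NEt3, DMAP) gives the primary 2,4-pentadienyl acetate F8. Under the conditions of step 11, F8 forms the same η3-pentadienylpalladium complex as 20 and should give 24.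

**Further compounds**

F1 | step 11 | (1S,4R)-5-bromo-8-hydroxycalamenene | Oc1cc(C)c(Br)c2c1[C@@H](C)CC[C@@H]2C(C)C
F2 | step 11 | (1S,4R)-5-bromo-8-acetoxycalamenene | CC(=O)Oc1cc(C)c(Br)c2c1[C@@H](C)CC[C@@H]2C(C)C
F3 | step 11 | [(1S,4R)-8-(methoxymethoxy)calamenen-7-yl]zinc chloride | Cl[Zn]c1c(C)cc2c(c1OCOC)[C@@H](C)CC[C@@H]2C(C)C
F4 | step 9 | (3S,6R)-6-isopropyl-3-methylcyclohex-1-ene-1-carbaldehyde | O=CC1=C[C@@H](C)CC[C@@H]1C(C)C
F5 | step 9 | [(1S,4R)-8-(methoxymethoxy)calamenen-7-yl][(3S,6R)-6-isopropyl-3-methylcyclohex-1-en-1-yl]methanol (carbinol epimers) | COCOc1c(C(O)C3=C[C@@H](C)CC[C@@H]3C(C)C)c(C)cc2c1[C@@H](C)CC[C@@H]2C(C)C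
F6 | step 9 | [(1S,4R)-8-(methoxymethoxy)calamenen-7-yl][(3S,6R)-6-isopropyl-3-methylcyclohex-1-en-1-yl]methanone | COCOc1c(C(=O)C3=C[C@@H](C)CC[C@@H]3C(C)C)c(C)cc2c1[C@@H](C)CC[C@@H]2C(C)C
F7 | step 10 | primary dienol, 3-[(1S,4R)-8-(methoxymethoxy)calamenen-7-yl]-3-[(3S,6R)-6-isopropyl-3-methylcyclohex-1-en-1-yl]-2-methylprop-2-en-1-ol (C=C geometry not fixed) | OCC(C)=C(C1=C[C@@H](C)CC[C@@H]1C(C)C)c1c(C)cc2c(c1OCOC)[C@@H](C)CC[C@@H]2C(C)C
F8 | step 10 | primary 2,4-pentadienyl acetate, acetate of F7 | CC(=O)OCC(C)=C(C1=C[C@@H](C)CC[C@@H]1C(C)C)c1c(C)cc2c(c1OCOC)[C@@H](C)CC[C@@H]2C(C)C
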